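Ring A, a 2-bromo-4-alkylphenol, is disconnected to a 4-substituted cyclohex-2-enone: the C1 carbonyl becomes the phenol oxygen, C2 receives the single bromine by enone α-bromination, and C4 carries the CH2 that links ring B, para to oxygen. The key step builds this six-membered carbocycle in one operation from an open-chain aldehyde and methyl vinyl ketone, forming the C4–C5 bond by enamine Michael addition and the C2=C3 bond by aldol condensation. Its precursor is 3-(3,5-dibromo-4-methoxyphenyl)propanal, in which ring B already carries both bromines and its phenol is masked as a methyl ether, so that ring B is inert to every later bromination.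

Key step: step 4

Remark: the target has no stereocentre and is achiral, so there is no enantiomer to select; the annulation product does contain one stereocentre (C4), which is made racemic on purpose and disappears when ring A is aromatised.

Step 1
Reactants: 1 methyl 3-(4-hydroxyphenyl)propanoate
Product: 3 methyl 3-(3,5-dibromo-4-hydroxyphenyl)propanoate, via monobromophenol ester 2 (not isolated)
Conditions: Br2 (2.1 equiv), AcOH, rt
Reagents that add atoms: bromine, BrBr
Why: Electrophilic aromatic bromination of a phenol whose para position is blocked by the side chain, so both bromines should enter ortho to OH in turn (via 2) and no further activated position remains, while the ester is inert.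

Step 2
Reactants: 3 methyl 3-(3,5-dibromo-4-hydroxyphenyl)propanoate
Product: 4 methyl 3-(3,5-dibromo-4-methoxyphenyl)propanoate
Conditions: MeI (1.5 equiv), K2CO3 (2 equiv), DMF, rt → 50 °C
Reagents that add atoms: iodomethane, CI
Why: Williamson ether synthesis, in which the acidic 2,6-dibromophenol is fully deprotonated by carbonate and the small electrophile MeI is alkylated at oxygen despite the two flanking bromines, the ester being stable to anhydrous K2CO3.

Step 3
Reactants: 4 methyl 3-(3,5-dibromo-4-methoxyphenyl)propanoate
Product: 6 3-(3,5-dibromo-4-methoxyphenyl)propanal, via aluminium hemiacetal 5 (not isolated)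
Conditions: DIBAL-H (1.05 equiv), CH2Cl2, −78 °C; MeOH quench at −78 °C, then aq. Rochelle salt
Reagents that add atoms: none
Why: Partial reduction of an ester with DIBAL-H, in which the tetrahedral aluminium hemiacetal 5 should persist at −78 °C and release the aldehyde only on work-up, with aryl bromides and the aryl methyl ether untouched at this temperature.

Step 4
Reactants: 6 3-(3,5-dibromo-4-methoxyphenyl)propanal, 7 methyl vinyl ketone (but-3-en-2-one)
Product: 11 4-[(3,5-dibromo-4-methoxyphenyl)methyl]cyclohex-2-en-1-one (racemic), via diethylamine enamine 8 (not isolated), via keto-aldehyde 9 (not isolated), via ketol 10 (not isolated)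
Conditions: 7 (1.5 equiv), Et2NH (0.3 equiv), MeCN, rt; evaporate; then aq. KOH, n-Bu4NOH (cat.), THF/Et2O, reflux
Reagents that add atoms: none
Why: Diethylamine condenses with aldehyde 6 to enamine 8, whose nucleophilic β-carbon adds to the terminal carbon of methyl vinyl ketone (amine-catalysed Michael addition, the catalytic form of the Stork enamine alkylation), and hydrolysis returns the amine and the 1,5-keto-aldehyde 9 with the C4–C5 bond in place. Hydroxide then forms the methyl-side enolate of the ketone, which attacks the formyl carbon in a 6-(enolendo)-exo-trig aldol closure to ketol 10, and E1cB loss of water gives the conjugated C2=C3 bond, so the whole sequence is a Robinson-type annulation. Only the six-membered carbocycle can close, because attack from the internal ketone CH2 or from the aldehyde α-carbon would give four-membered rings. The one new stereocentre, C4, is formed racemic with an achiral amine and needs no control, since it becomes an sp2 carbon of ring A in step 6. The selectivity required is a single alkylation at the α-CH2 of the aldehyde without self-aldol: the α-branched adduct 9 forms an enamine far more slowly than linear 6, the Michael stage runs under weakly basic amine catalysis where aldehyde self-condensation is slow, and strong base is added only after 6 is consumed. The feature exploited is the para relationship in ring A between the oxygen-bearing carbon and the carbon bearing the benzylic CH2, which is exactly the C1/C4 pattern this annulation lays down.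

Step 5
Reactants: 11 4-[(3,5-dibromo-4-methoxyphenyl)methyl]cyclohex-2-en-1-one (racemic)
Product: 13 2-bromo-4-[(3,5-dibromo-4-methoxyphenyl)methyl]cyclohex-2-en-1-one (racemic), via 2,3-dibromo ketone 12 (not isolated)
Conditions: Br2 (1.05 equiv), CH2Cl2, 0 °C; then Et3N (1.6 equiv), 0 °C → rt
Reagents that add atoms: bromine, BrBr
Why: Bromine addition to the enone C2=C3 bond gives dibromide 12 and triethylamine removes the acidic C2–H with expulsion of the C3 bromide (addition–elimination α-bromination of a cyclic enone), while the 2,6-dibromoanisole ring, with no free position ortho or para to oxygen, should not react with Br2 in the absence of a Lewis acid.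

Step 6
Reactants: 13 2-bromo-4-[(3,5-dibromo-4-methoxyphenyl)methyl]cyclohex-2-en-1-one (racemic)
Product: 16 2-bromo-4-[(3,5-dibromo-4-methoxyphenyl)methyl]phenol, via 2,6-dibromo enone 14 (not isolated), via dienone tautomer 15 (not isolated)
Conditions: CuBr2 (2.1 equiv), LiBr (1 equiv), MeCN, reflux
Reagents that add atoms: none
Why: Copper(II) bromide halogenates the ketone through its enol at C6 to give 14, loss of HBr across C5–C6 gives the cross-conjugated dienone 15 and a proton shift from C4 to oxygen delivers the phenol (the copper(II) bromide/lithium bromide aromatisation known for cyclohex-2-enones), so the vinylic bromine fixed at C2 in step 5 should end up as the only bromine of ring A, ortho to the new OH, and the C4 stereocentre is erased.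

Step 7
Reactants: 16 2-bromo-4-[(3,5-dibromo-4-methoxyphenyl)methyl]phenol
Product: 18 2-bromo-4-[(3,5-dibromo-4-hydroxyphenyl)methyl]phenol (target; also named 2,6-dibromo-4-[(3-bromo-4-hydroxyphenyl)methyl]phenol), via bis-O-dibromoboryl intermediate 17 (not isolated)
Conditions: BBr3 (3 equiv), CH2Cl2, −78 °C → rt; then H2O, 0 °C
Reagents that add atoms: none
Why: Lewis-acid cleavage of an aryl methyl ether, in which BBr3 coordinates the methoxy oxygen and bromide removes the methyl group by SN2, the free phenol of ring A is merely O-borylated, and water hydrolyses both B–O bonds of 17 while the three aryl bromides are unaffected.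

Compound list
1 | methyl 3-(4-hydroxyphenyl)propanoate | COC(=O)CCc1ccc(O)cc1 | starting material
2 | methyl 3-(3-bromo-4-hydroxyphenyl)propanoate (not isolated) | COC(=O)CCc1ccc(O)c(Br)c1 | intermediate
3 | methyl 3-(3,5-dibromo-4-hydroxyphenyl)propanoate | COC(=O)CCc1cc(Br)c(O)c(Br)c1 | intermediate
4 | methyl 3-(3,5-dibromo-4-methoxyphenyl)propanoate | COC(=O)CCc1cc(Br)c(OC)c(Br)c1 | intermediate
5 | diisobutylaluminium hemiacetal of ester 4, [3-(3,5-dibromo-4-methoxyphenyl)-1-methoxypropoxy]bis(2-methylpropyl)alumane (racemic, not isolated) | COC(CCc1cc(Br)c(OC)c(Br)c1)O[Al](CC(C)C)CC(C)C | intermediate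
6 | 3-(3,5-dibromo-4-methoxyphenyl)propanal | COc1c(Br)cc(CCC=O)cc1Br | intermediate
7 | methyl vinyl ketone (but-3-en-2-one) | CC(=O)C=C | starting material
8 | (E)-3-(3,5-dibromo-4-methoxyphenyl)-N,N-diethylprop-1-en-1-amine (not isolated) | CCN(CC)/C=C/Cc1cc(Br)c(OC)c(Br)c1 | intermediate
9 | 2-[(3,5-dibromo-4-methoxyphenyl)methyl]-5-oxohexanal (racemic, not isolated) | COc1c(Br)cc(CC(C=O)CCC(C)=O)cc1Br | intermediate
10 | 4-[(3,5-dibromo-4-methoxyphenyl)methyl]-3-hydroxycyclohexan-1-one (racemic mixture of diastereomers, not isolated) | COc1c(Br)cc(CC2CCC(=O)CC2O)cc1Br | intermediate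
11 | 4-[(3,5-dibromo-4-methoxyphenyl)methyl]cyclohex-2-en-1-one (racemic) | COc1c(Br)cc(CC2C=CC(=O)CC2)cc1Br | intermediate
12 | 2,3-dibromo-4-[(3,5-dibromo-4-methoxyphenyl)methyl]cyclohexan-1-one (racemic mixture of diastereomers, not isolated) | COc1c(Br)cc(CC2CCC(=O)C(Br)C2Br)cc1Br | intermediate
13 | 2-bromo-4-[(3,5-dibromo-4-methoxyphenyl)methyl]cyclohex-2-en-1-one (racemic) | COc1c(Br)cc(CC2C=C(Br)C(=O)CC2)cc1Br | intermediate
14 | 2,6-dibromo-4-[(3,5-dibromo-4-methoxyphenyl)methyl]cyclohex-2-en-1-one (racemic mixture of diastereomers, not isolated) | COc1c(Br)cc(CC2C=C(Br)C(=O)C(Br)C2)cc1Br | intermediate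
15 | 2-bromo-4-[(3,5-dibromo-4-methoxyphenyl)methyl]cyclohexa-2,5-dien-1-one (racemic, keto tautomer of 16, not isolated) | COc1c(Br)cc(CC2C=CC(=O)C(Br)=C2)cc1Br | intermediate
16 | 2-bromo-4-[(3,5-dibromo-4-methoxyphenyl)methyl]phenol | COc1c(Br)cc(Cc2ccc(O)c(Br)c2)cc1Br | intermediate
17 | bis(O-dibromoboryl) derivative of the target bisphenol (not isolated) | BrB(Br)Oc1ccc(Cc2cc(Br)c(OB(Br)Br)c(Br)c2)cc1Br | intermediate
18 | 2-bromo-4-[(3,5-dibromo-4-hydroxyphenyl)methyl]phenol (achiral) | Oc1ccc(Cc2cc(Br)c(O)c(Br)c2)cc1Br | target

Total step count: 7
Longest linear sequence: 7 steps (from 1 to 18; methyl vinyl ketone 7 enters as a commercial component in step 4)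

Steps most likely to fail

Step 4. Self-aldol condensation of the unbranched aldehyde, a second Michael addition at the same α-carbon, or polymerisation of the vinyl ketone could outrun the catalytic cycle. The fallback sets out from aldehyde 6 and replaces catalytic turnover by a stoichiometric, separately prepared nucleophile, so that free aldehyde, amine and enone never coexist. Aldehyde 6 is condensed with piperidine (K2CO3, toluene, 0 °C → rt) and the enamine 1-[(E)-3-(3,5-dibromo-4-methoxyphenyl)prop-1-en-1-yl]piperidine F1 is isolated. F1 is then treated with methyl vinyl ketone 7 in dioxane, and the adduct is hydrolysed and cyclised with AcOH/NaOAc/H2O at reflux (Stork enamine annulation). This passes through 9 and 10 and comes back to the route at enone 11.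

Step 6. Enolisation of the α-bromo enone toward C6 may be slow, and any copper(II) left once the phenol has formed could brominate its free ortho position. The fallback sets out from 13 and uses selenoxide elimination, so no electrophilic bromine is present when the arene appears. Kinetic deprotonation at C6 (LiHMDS, THF, −78 °C) and trapping with PhSeCl should give 2-bromo-4-[(3,5-dibromo-4-methoxyphenyl)methyl]-6-(phenylselanyl)cyclohex-2-en-1-one F2. Oxidation (H2O2, pyridine, CH2Cl2, 0 °C) gives the selenoxide 2-bromo-4-[(3,5-dibromo-4-methoxyphenyl)methyl]-6-(phenylseleninyl)cyclohex-2-en-1-one F3, which undergoes syn-elimination across C5–C6 to dienone 15 and tautomerises, coming back to the route at 16.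

Step 5. The HBr formed during bromine addition may trigger enol bromination at C6 or premature aromatisation, so that addition–elimination does not stop cleanly at the mono-bromo enone. The fallback sets out from 11 and inverts the order of events, aromatising first and brominating the arene second. With CuBr2/LiBr in MeCN at reflux, 11 is brominated at C6 to 6-bromo-4-[(3,5-dibromo-4-methoxyphenyl)methyl]cyclohex-2-en-1-one F4. F4 loses HBr to 4-[(3,5-dibromo-4-methoxyphenyl)methyl]cyclohexa-2,5-dien-1-one F5, which tautomerises to 4-[(3,5-dibromo-4-methoxyphenyl)methyl]phenol F6. Ortho-monobromination of this para-substituted phenol (NBS 1.0 equiv, p-TsOH 10 mol%, MeOH, rt) then comes back to the route at 16, bypassing 13 and step 6. Over-bromination is limited by the reagent stoichiometry and by the deactivating effect of the first bromine.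

Further compounds
F1 | step 4 | 1-[(E)-3-(3,5-dibromo-4-methoxyphenyl)prop-1-en-1-yl]piperidine | COc1c(Br)cc(C/C=C/N2CCCCC2)cc1Br
F2 | step 6 | 2-bromo-4-[(3,5-dibromo-4-methoxyphenyl)methyl]-6-(phenylselanyl)cyclohex-2-en-1-one (racemic mixture of diastereomers) | COc1c(Br)cc(CC2C=C(Br)C(=O)C([Se]c3ccccc3)C2)cc1Br
F3 | step 6 | 2-bromo-4-[(3,5-dibromo-4-methoxyphenyl)methyl]-6-(phenylseleninyl)cyclohex-2-en-1-one (mixture of stereoisomers, not isolated) | COc1c(Br)cc(CC2C=C(Br)C(=O)C([Se](=O)c3ccccc3)C2)cc1Br
F4 | step 5 | 6-bromo-4-[(3,5-dibromo-4-methoxyphenyl)methyl]cyclohex-2-en-1-one (racemic mixture of diastereomers, not isolated) | COc1c(Br)cc(CC2C=CC(=O)C(Br)C2)cc1Br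
F5 | step 5 | 4-[(3,5-dibromo-4-methoxyphenyl)methyl]cyclohexa-2,5-dien-1-one (not isolated) | COc1c(Br)cc(CC2C=CC(=O)C=C2)cc1Br
F6 | step 5 | 4-[(3,5-dibromo-4-methoxyphenyl)methyl]phenol | COc1c(Br)cc(Cc2ccc(O)cc2)cc1Br
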